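The target is disconnected at C3–prenyl and C1–C2, because the bridge C2(Me2)–C3–C4 is itself a prenyl unit hung on the quaternary bridgehead C5 of a five-membered ring (C1, C7, C6, C5, C8), and C1 is an enolisable tricarbonyl carbon. A prenyltransferase adds the dimethylallyl cation of DMAPP to C3 of one of two enantiotopic prenyl groups and lets enolate carbon C1 trap the C2 cation. This closes the six-membered ring C1–C2–C3–C4–C5–C8 and sets C1, C3 and C5 at once. The precursor is achiral cohulupone, a 3-isobutyryl-5,5-diprenylcyclopentane-1,2,4-trione, assembled from a β-diketone, diethyl oxalate and prenyl bromide. The C6 acyl carbinol is added afterwards by reduction, esterification and O-to-C acyl shift.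

Key step: step 4

Numbering of the bicycle: C1 isobutyryl bridgehead, C2 CMe2, C3 CH-prenyl, C4 CH2, C5 prenyl bridgehead, C6 carbinol (ketone in 11), C7 ketone, C8 bridging ketone. Exo is the face of C6/C7 turned to C8, endo the face turned to C3.
Remark: 6 and 7 are racemic at their prenyl-bearing CH, an enolisable centre that becomes a non-stereogenic quaternary carbon in step 3.
Remark: 10 is drawn as the free acid and used as its commercial ammonium salt.
Remark: the C5 descriptor changes from R in 11 to S from 17 onwards only because C6 falls below C8 in CIP rank once it is sp3; no bond at C5 is touched.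
Remark: the target is taken in the open-chain Z hydroxy-enone form in which it is drawn.

Step 1
Reactants: 1 5-methylhexane-2,4-dione; 2 prenyl bromide
Product: 4 2,9-dimethyldec-8-ene-3,5-dione, via dilithium dianion 3 (not isolated)
Conditions: LiN(iPr)2 (2.1 equiv), THF, −78 to 0 °C; then prenyl bromide (1.0 equiv), −78 to 0 °C; 1 M HCl
Reagents that add atoms: none
Why: Hauser-type γ-alkylation of a β-diketone dianion, in which the second deprotonation takes the unhindered terminal methyl in preference to the isopropyl methine and the dianion then reacts at this last-formed, most basic carbon with the primary allylic bromide by SN2; no stereocentre is formed.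

Step 2
Reactants: 4 2,9-dimethyldec-8-ene-3,5-dione; 5 diethyl oxalate
Product: 7 3-isobutyryl-5-prenylcyclopentane-1,2,4-trione (racemic enol form), via oxalyl triketo ester 6 (not isolated)
Conditions: NaOEt (2.5 equiv), EtOH, 0 °C to reflux; then 2 M HCl, 0 °C
Reagents that add atoms: none
Why: Crossed Claisen acylation by the non-enolisable diester at the methylene that is α to one ketone only, then Dieckmann closure of the second ester group onto the methylene between the two ketones, is the classical double oxalate condensation that turns ketones with two α-methylene groups into cyclopentane-1,2,4-triones; it is driven by the doubly deprotonated product, which closure through the isopropyl methine could not give.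

Step 3
Reactants: 7 3-isobutyryl-5-prenylcyclopentane-1,2,4-trione; 2 prenyl bromide
Product: 9 cohulupone, via dilithium dianion 8 (not isolated)
Conditions: LiN(SiMe3)2 (2.1 equiv), THF, −78 to −20 °C; then prenyl bromide (1.05 equiv), −78 to 0 °C; 1 M HCl
Reagents that add atoms: none
Why: Double deprotonation (enol OH, then the ring C–H between two carbonyls) gives a dianion that is C-alkylated at its last-formed, least delocalised carbon, the prenyl-bearing ring carbon, as in the closing geminal prenylation of the classical hop β-acid syntheses; the acyl-bearing carbon stays masked in the tricarbonyl anion, and the new quaternary carbon carries two identical groups, so 9 is achiral.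

Step 4
Reactants: 9 cohulupone; 10 dimethylallyl diphosphate (1.5 equiv)
Product: 11 (1R,3R,5R)-1-isobutyryl-2,2-dimethyl-3,5-diprenylbicyclo[3.2.1]octane-6,7,8-trione
Conditions: evolved UbiA-family prenyltransferase (Saccharomyces cerevisiae microsomes), MgCl2, Tris-HCl buffer pH 7.5, dodecane overlay, 30 °C
Reagents that add atoms: none
Why: Proposed new method: Mg-assisted loss of diphosphate from 10 in the active site gives a dimethylallyl cation, the trisubstituted alkene of one prenyl group on C5 of the enolate of 9 adds to it through its CH terminus (the future C3), and the tertiary cation that results at C2 is quenched by the acyl-bearing enolate carbon C1, so C3–prenyl and C1–C2 form in one turnover. The nearest known reaction type is the biosynthetic prenylative cation–olefin bicyclisation by which a membrane prenyltransferase builds the bicyclo[3.3.1]nonane core of hyperforin-type acylphloroglucinols from a gem-diprenyl six-membered enol; the five-membered trione 9 has not been shown as a substrate. The ring C1–C2–C3–C4–C5–C8 closes in the 6-endo mode with respect to the prenyl alkene (enol-exo for the nucleophile) through a chair. C3 is set by anti addition across the alkene in that chair, which puts the new prenyl equatorial and antiperiplanar to C1–C2, whereas C1 and C5 are tied cis by the bridge and their absolute sense follows from which enantiotopic prenyl group the pocket offers to the cation. The step needs enantiotopic-group selection, C- instead of O-capture of the cation and prenyl transfer to the alkene instead of the enolate; the substrate contributes a quaternary C5, a single nucleophilic carbon (C1) held five atoms from C2 and a delocalised, weakly nucleophilic tricarbonyl anion, and the remainder has to come from screening and directed evolution of the enzyme.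

Step 5
Reactants: 12 2-methylbut-3-yn-2-ol
Product: 13 triethyl[(2-methylbut-3-yn-2-yl)oxy]silane
Conditions: Et3SiCl, imidazole, DMF, 0 °C to rt
Reagents that add atoms: chlorotriethylsilane, CC[Si](Cl)(CC)CC
Why: Silyl ether formation on a tertiary propargylic alcohol is routine, and the triethylsilyl group should survive organolithium, hydrogenation and amide base yet leave under buffered fluoride.

Step 6
Reactants: 13 triethyl[(2-methylbut-3-yn-2-yl)oxy]silane
Product: 15 4-methyl-4-(triethylsilyloxy)pent-2-ynoic acid, via lithium acetylide 14 (not isolated)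
Conditions: n-BuLi, THF, −78 °C; CO2; then 1 M HCl to pH 3, 0 °C
Reagents that add atoms: carbon dioxide, O=C=O
Why: Deprotonation of the terminal alkyne and carboxylation of the lithium acetylide is the standard route to alk-2-ynoic acids.

Step 7
Reactants: 15 4-methyl-4-(triethylsilyloxy)pent-2-ynoic acid
Product: 16 (Z)-4-methyl-4-(triethylsilyloxy)pent-2-enoic acid
Conditions: H2 (1 atm), Pd on CaCO3 poisoned with Pb(OAc)2 (Lindlar catalyst), quinoline, EtOAc, rt
Reagents that add atoms: none
Why: Lindlar semi-hydrogenation delivers H2 syn to the alkyne and so fixes the Z alkene, while the silyl ether keeps the acid from closing to the butenolide.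

Step 8
Reactants: 11 (1R,3R,5R)-1-isobutyryl-2,2-dimethyl-3,5-diprenylbicyclo[3.2.1]octane-6,7,8-trione
Product: 17 (1R,3R,5S,6R)-6-hydroxy-1-isobutyryl-2,2-dimethyl-3,5-diprenylbicyclo[3.2.1]octane-7,8-dione (6-OH endo)
Conditions: Zn dust, AcOH, THF, 0 °C
Reagents that add atoms: none
Why: Dissolving-metal reduction of a 1,2-diketone to its acyloin touches only the vicinal C6/C7 dione, the most easily reduced carbonyl pair, and protonation of the zinc enediolate at the less hindered C6 from the exo face should give the endo alcohol; C6 is only a temporary stereocentre, and a C7-hydroxy isomer shares the same enediol and should converge in step 10, where the acyl group can move between O6 and O7 of the enediolate.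

Step 9
Reactants: 17 6-endo-hydroxy-7,8-dione; 16 (Z)-4-methyl-4-(triethylsilyloxy)pent-2-enoic acid
Product: 18 (1R,3R,5S,6R)-1-isobutyryl-2,2-dimethyl-7,8-dioxo-3,5-diprenylbicyclo[3.2.1]octan-6-yl (Z)-4-methyl-4-(triethylsilyloxy)pent-2-enoate
Conditions: DCC, DMAP (cat.), CH2Cl2, −20 to 0 °C
Reagents that add atoms: none
Why: Steglich esterification acylates the secondary alcohol under neutral conditions, and the low temperature is meant to preserve the Z alkene and the acyloin; no stereocentre changes.

Step 10
Reactants: 18 C6 ester of the Z acid
Product: 20 (1R,3R,5S,6S)-6-hydroxy-1-isobutyryl-2,2-dimethyl-6-[(Z)-4-methyl-4-(triethylsilyloxy)pent-2-enoyl]-3,5-diprenylbicyclo[3.2.1]octane-7,8-dione, via lithium enolate 19 (not isolated)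
Conditions: LiN(SiMe3)2 (1.2 equiv), THF, −78 to −30 °C; then AcOH, −78 °C
Reagents that add atoms: none
Why: In a Chan-type rearrangement the enolate formed by removal of the exo C6–H undergoes an intramolecular 1,2 O-to-C acyl shift through an alkoxy-oxirane (known for α-acyloxy esters and ketones), and the acyl group should swing onto C6 over the exo face because the endo face is screened by the axial C3–H, which sets C6 with the acyl exo and the hydroxyl endo (6S); lithium chelation of the new alkoxide by its two flanking carbonyls and loss of the strained bridge enolate should drive it.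

Step 11
Reactants: 20 triethylsilyl ether of the target
Product: 21 target, (1R,3R,5S,6S)-6-hydroxy-6-[(Z)-4-hydroxy-4-methylpent-2-enoyl]-1-isobutyryl-2,2-dimethyl-3,5-diprenylbicyclo[3.2.1]octane-7,8-dione
Conditions: HF·pyridine, pyridine, THF, 0 °C
Reagents that add atoms: none
Why: Buffered fluoride desilylation cleaves the tertiary triethylsilyl ether without the basic conditions that could reverse the acyl shift or cleave the β-dicarbonyl units, so the four stereocentres and the Z alkene should stay untouched.

Compound list
1 | 5-methylhexane-2,4-dione | CC(C)C(=O)CC(C)=O | starting material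
2 | prenyl bromide, 1-bromo-3-methylbut-2-ene | CC(C)=CCBr | starting material
3 | dilithium dianion of 1 (dienediolate, terminal CH2 deprotonated) | C=C(O[Li])C=C(O[Li])C(C)C | intermediate
4 | 2,9-dimethyldec-8-ene-3,5-dione | CC(C)C(=O)CC(=O)CCC=C(C)C | intermediate
5 | diethyl oxalate | CCOC(=O)C(=O)OCC | starting material
6 | ethyl 7-methyl-3-(3-methylbut-2-en-1-yl)-2,4,6-trioxooctanoate (racemic) | CCOC(=O)C(=O)C(CC=C(C)C)C(=O)CC(=O)C(C)C | intermediate
7 | 3-isobutyryl-5-prenylcyclopentane-1,2,4-trione (enol form, racemic at C5) | CC(C)C(=O)C1=C(O)C(=O)C(CC=C(C)C)C1=O | intermediate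
8 | dilithium dianion of 7 | CC(C)C(O[Li])=C1C(=O)C(=O)C(CC=C(C)C)=C1O[Li] | intermediate
9 | cohulupone, 3-isobutyryl-5,5-diprenylcyclopentane-1,2,4-trione (enol form) | CC(C)C(=O)C1=C(O)C(=O)C(CC=C(C)C)(CC=C(C)C)C1=O | intermediate
10 | dimethylallyl diphosphate (DMAPP) | CC(C)=CCOP(=O)(O)OP(=O)(O)O | starting material
11 | (1R,3R,5R)-1-isobutyryl-2,2-dimethyl-3,5-diprenylbicyclo[3.2.1]octane-6,7,8-trione (3-prenyl equatorial) | CC(C)=CC[C@@H]1C[C@]2(CC=C(C)C)C(=O)[C@@](C(=O)C(C)C)(C(=O)C2=O)C1(C)C | intermediate
12 | 2-methylbut-3-yn-2-ol | CC(C)(O)C#C | starting material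
13 | triethyl[(2-methylbut-3-yn-2-yl)oxy]silane | CC[Si](CC)(CC)OC(C)(C)C#C | intermediate
14 | lithium acetylide of 13 | CC[Si](CC)(CC)OC(C)(C)C#C[Li] | intermediate
15 | 4-methyl-4-(triethylsilyloxy)pent-2-ynoic acid | CC[Si](CC)(CC)OC(C)(C)C#CC(=O)O | intermediate
16 | (Z)-4-methyl-4-(triethylsilyloxy)pent-2-enoic acid | CC[Si](CC)(CC)OC(C)(C)/C=C\C(=O)O | intermediate
17 | (1R,3R,5S,6R)-6-hydroxy-1-isobutyryl-2,2-dimethyl-3,5-diprenylbicyclo[3.2.1]octane-7,8-dione (6-OH endo) | CC(C)=CC[C@@H]1C[C@]2(CC=C(C)C)C(=O)[C@@](C(=O)C(C)C)(C(=O)[C@@H]2O)C1(C)C | intermediate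
18 | C6 (endo) ester of 17 with acid 16 | CC(C)=CC[C@@H]1C[C@]2(CC=C(C)C)C(=O)[C@@](C(=O)C(C)C)(C(=O)[C@@H]2OC(=O)/C=C\C(C)(C)O[Si](CC)(CC)CC)C1(C)C | intermediate
19 | lithium C6=C7 enolate of 18 | CC(C)=CC[C@@H]1C[C@]2(CC=C(C)C)C(=O)[C@@](C(=O)C(C)C)(C(O[Li])=C2OC(=O)/C=C\C(C)(C)O[Si](CC)(CC)CC)C1(C)C | intermediate
20 | triethylsilyl ether of the target (1R,3R,5S,6S; 6-acyl exo, 6-OH endo) | CC(C)=CC[C@@H]1C[C@]2(CC=C(C)C)C(=O)[C@@](C(=O)C(C)C)(C(=O)[C@@]2(O)C(=O)/C=C\C(C)(C)O[Si](CC)(CC)CC)C1(C)C | intermediate
21 | (1R,3R,5S,6S)-6-hydroxy-6-[(Z)-4-hydroxy-4-methylpent-2-enoyl]-1-isobutyryl-2,2-dimethyl-3,5-diprenylbicyclo[3.2.1]octane-7,8-dione | CC(C)=CC[C@@H]1C[C@]2(CC=C(C)C)C(=O)[C@@](C(=O)C(C)C)(C(=O)[C@@]2(O)C(=O)/C=C\C(C)(C)O)C1(C)C | target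

Total step count: 11. Longest linear sequence: 8 steps (1, 2, 3, 4, 8, 9, 10, 11); steps 5–7 are the side-chain branch.

Steps most likely to fail

Step 4 (Proposed new method). The enzyme may not turn over the five-membered substrate, may prenylate the enolate at carbon or oxygen instead of the alkene, may let an enol oxygen capture the cation, or may select the wrong enantiotopic prenyl group. The fallback sets out from cohulupone 9 and comes back at trione 11, using an epoxide-opening cyclisation followed by radical allylation. One prenyl group of 9 is epoxidised under Shi conditions (fructose-derived Shi ketone of the D series, KHSO5 as Oxone, K2CO3 buffer, MeCN/H2O, 0 °C, one equivalent of oxidant). This should fix the oxirane CH as R in the cohulupone mono-epoxide F1, formed as both C5 epimers because the reagent cannot tell the enantiotopic prenyl groups apart. BF3·OEt2 in CH2Cl2 at −78 °C opens the epoxide at its tertiary carbon with attack of the enol carbon C1 through the same chair. Only the C5 epimer in which the C3–O bond can lie equatorial should close to the 3-hydroxy trione F2, which is separated from the material derived from the other epimer, so half of the material is lost. The alcohol is converted into the phenyl thionocarbonate F3 (PhOC(S)Cl, pyridine, DMAP, CH2Cl2). Keck radical allylation (Bu3SnCH2CH=CH2, AIBN, PhH, 80 °C) from the open face should give the 3-allyl trione F4 with the side chain equatorial. Cross-metathesis with 2-methylbut-2-ene (second-generation Grubbs catalyst, CH2Cl2, 40 °C) turns allyl into prenyl and gives 11.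

Step 10. The acyl-shift equilibrium may lie on the side of the enolate of the ester, the tertiary alkoxide may fragment by retro-aldol or retro-Claisen cleavage, and the Z alkene may isomerise. The fallback sets out from acyloin 17 and silyl ether 13 and comes back at 20, forming the C6–C bond by an aldol addition instead of an acyl transfer. Silyl ether 13 is formylated (n-BuLi, THF, −78 °C; DMF) to 4-methyl-4-(triethylsilyloxy)pent-2-ynal F5. The enediolate of 17 (LiN(SiMe3)2, 2.2 equiv, THF, −78 °C) should add to F5 at C6 from the exo face to give the propargylic diol F6, a mixture at the new carbinol carbon. Dess–Martin periodinane oxidises the secondary propargylic alcohol to the ynone F7, and Lindlar semi-hydrogenation (H2, Pd on CaCO3 poisoned with Pb(OAc)2, quinoline) gives 20.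

Step 9. The activated Z acid may isomerise to E or lactonise with loss of the silyl group while the hindered endo alcohol acylates slowly. The fallback sets out from acyloin 17 and alkynoic acid 15 and comes back at ester 18, making the Z geometry after the C–O bond. Alcohol 17 is esterified with 15 (DCC, DMAP, CH2Cl2, 0 °C), which has no alkene geometry to lose, to give the alkynoate ester F8. Lindlar semi-hydrogenation of F8 then gives 18.

Further compounds
F1 | step 4 | cohulupone mono-epoxide, R at the oxirane CH, both C5 epimers | CC(C)C(=O)C1=C(O)C(=O)C(CC=C(C)C)(C[C@H]2OC2(C)C)C1=O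
F2 | step 4 | 3-hydroxy analogue of 11, OH equatorial, bridgeheads as in 11 | O[C@@H]1C[C@]2(CC=C(C)C)C(=O)[C@@](C(=O)C(C)C)(C(=O)C2=O)C1(C)C
F3 | step 4 | O-phenyl thionocarbonate of F2 | S=C(Oc1ccccc1)O[C@@H]1C[C@]2(CC=C(C)C)C(=O)[C@@](C(=O)C(C)C)(C(=O)C2=O)C1(C)C
F4 | step 4 | 3-allyl analogue of 11, allyl equatorial | C=CC[C@@H]1C[C@]2(CC=C(C)C)C(=O)[C@@](C(=O)C(C)C)(C(=O)C2=O)C1(C)C
F5 | step 10 | 4-methyl-4-(triethylsilyloxy)pent-2-ynal | O=CC#CC(C)(C)O[Si](CC)(CC)CC
F6 | step 10 | C6 aldol adduct of 17 and F5, propargylic diol, carbinol carbon undefined | CC(C)=CC[C@@H]1C[C@]2(CC=C(C)C)C(=O)[C@@](C(=O)C(C)C)(C(=O)[C@@]2(O)C(O)C#CC(C)(C)O[Si](CC)(CC)CC)C1(C)C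
F7 | step 10 | ynone analogue of 20 | CC(C)=CC[C@@H]1C[C@]2(CC=C(C)C)C(=O)[C@@](C(=O)C(C)C)(C(=O)[C@@]2(O)C(=O)C#CC(C)(C)O[Si](CC)(CC)CC)C1(C)C
F8 | step 9 | C6 ester of 17 with alkynoic acid 15 | CC(C)=CC[C@@H]1C[C@]2(CC=C(C)C)C(=O)[C@@](C(=O)C(C)C)(C(=O)[C@@H]2OC(=O)C#CC(C)(C)O[Si](CC)(CC)CC)C1(C)C
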